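**Retrosynthetic overview**
1. Target ⇒ bis-silyl ether. Ring B (cycloheptenone) is closed last by ring-closing metathesis across C7=C8, joining a vinyl carbinol and an isopropenyl ketone.
2. Isopropenyl ketone ⇒ α-methylenation of a C1–CH2–CO–Et ketone. That ketone ⇒ key oxidative 1,2-shift, in which the quaternary ring carbon C1 moves from C9 to C10 of a but-1-en-2-yl group.
3. Tertiary aroyl ester at C4 ⇒ iPrMgCl addition to the cyclopentanone, with the alkoxide trapped by an aroyl chloride made from a protected 4-bromophenol and CO2.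
4. C1, C5 and C6 ⇒ one-pot enantioselective conjugate addition of an alkenylaluminium (from but-1-yne) to 3-methylcyclopent-2-enone, followed by anti aldol with acrolein.
5. Ring order: ring A is bought as the cyclopentenone; ring B is formed in the penultimate step.

Assumption and convention: compound 8 and the chiral imidazolinium NHC precursor are bought. Comments use daucane numbering (C1 quaternary CMe, C4 C–O–aroyl, C5 ring-fusion CH, C6 CHOH, C7=C8(Me), C9 C=O, C10 CH2).

**Step 1**
Reactants: 1 but-1-yne; 2 3-methylcyclopent-2-en-1-one; 3 acrolein (prop-2-enal)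
Product: 6 (2S,3S)-3-(but-1-en-2-yl)-2-[(1S)-1-hydroxyprop-2-en-1-yl]-3-methylcyclopentan-1-one, via but-1-en-2-yl(diisobutyl)aluminium 4 (not isolated), via diisobutylaluminium enolate 5 (not isolated)
Conditions: 1, iBu2AlH, NiCl2(dppp) (3 mol %), THF, 0 to 22 °C; then 2, Cu(OTf)2 (5 mol %), chiral sulfonate-bearing imidazolinium salt (NHC precursor, 5 mol %), −30 °C; then 3, −78 °C; aqueous work-up
Reagents that add atoms: none
Why: Nickel-catalysed α-selective hydroalumination gives the 1,1-disubstituted alkenylaluminium, its copper–NHC-catalysed enantioselective conjugate addition sets quaternary C1 (ligand enantiomer chosen for S), and the E-configured ring enolate then adds to acrolein through a closed Zimmerman–Traxler aldol transition state on the face anti to the bulky butenyl group, which sets C5 (trans) and the anti carbinol C6.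

**Step 2**
Reactants: 6 aldol from step 1
Product: 7 (2S,3S)-3-(but-1-en-2-yl)-2-[(1S)-1-{[tert-butyl(dimethyl)silyl]oxy}prop-2-en-1-yl]-3-methylcyclopentan-1-one
Conditions: TBSOTf, 2,6-lutidine, CH2Cl2, −78 to 0 °C
Reagents that add atoms: tert-butyldimethylsilyl triflate, CC(C)(C)[Si](C)(C)OS(=O)(=O)C(F)(F)F
Why: O-silylation of a secondary alcohol with a silyl triflate and a hindered base is cold and mild enough to avoid retro-aldol and epimerisation at C5, and it creates no new stereocentre.

**Step 3**
Reactants: 8 (4-bromophenoxy)(tert-butyl)dimethylsilane; 9 carbon dioxide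
Product: 11 4-{[tert-butyl(dimethyl)silyl]oxy}benzoic acid, via aryllithium 10 (not isolated)
Conditions: n-BuLi, THF, −78 °C; CO2 (g); 1 M HCl to pH 4
Reagents that add atoms: none
Why: Bromine–lithium exchange followed by carboxylation of the aryllithium works here because the phenolic silyl ether survives the cold basic medium and the brief mild acid work-up.

**Step 4**
Reactants: 7 silyl ether ketone; 11 protected benzoic acid; 12 isopropylmagnesium chloride
Product: 15 (1R,2S,3S)-3-(but-1-en-2-yl)-2-[(1S)-1-{[tert-butyl(dimethyl)silyl]oxy}prop-2-en-1-yl]-3-methyl-1-(propan-2-yl)cyclopentyl 4-{[tert-butyl(dimethyl)silyl]oxy}benzoate, via aroyl chloride 13 (not isolated), via chloromagnesium alkoxide 14 (not isolated)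
Conditions: 11, 1-chloro-N,N,2-trimethylprop-1-en-1-amine, CH2Cl2, 0 °C (gives 13); separately 7, 12, LaCl3·2LiCl, THF, −78 to 0 °C; then 13, DMAP (10 mol %), 0 to 40 °C
Reagents that add atoms: none
Why: Lanthanum-assisted Grignard 1,2-addition suppresses enolisation and reduction, the nucleophile attacks the face opposite to the adjacent C5 side chain so that the new C4–O bond is cis to it (R), and the hindered alkoxide is O-acylated in the same flask by the acid chloride made under neutral conditions.

**Step 5**
Reactants: 15 butenyl ester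
Product: 17 (1R,2S,3R)-2-[(1S)-1-{[tert-butyl(dimethyl)silyl]oxy}prop-2-en-1-yl]-3-methyl-3-(2-oxobutyl)-1-(propan-2-yl)cyclopentyl 4-{[tert-butyl(dimethyl)silyl]oxy}benzoate, via hydroxyalkyl(phenyl)iodonium tosylate 16 (not isolated)
Conditions: PhI(OH)OTs (1.1 equiv), 2,6-di-tert-butyl-4-methylpyridine (1.2 equiv), MeCN–H2O 10:1, 0 °C to rt
Reagents that add atoms: water, O
Why: Proposed new method: electrophilic trivalent iodine adds to the terminal carbon (C10) of the electron-richer 1,1-disubstituted alkene and water to the internal carbon (C9); the neopentyl-type primary C–I bond of 16 cannot be displaced directly, so loss of iodobenzene is coupled to a semipinacol 1,2-shift from the carbinol carbon, in which the tertiary ring carbon C1 (migratory aptitude tert-alkyl far above ethyl, and held anti to the leaving group for steric reasons) moves from C9 to C10 with retention (the descriptor changes S to R only through priorities) and forms the C1–C10 bond and the C9 ketone; the closest known reaction types are the Koser-type oxidative rearrangement of 1,1-disubstituted styrenes (aryl shift) and the ring enlargement of methylenecycloalkanes by trivalent iodine or trivalent thallium.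

**Step 6**
Reactants: 17 2-oxobutyl ester; 18 formaldehyde (as paraformaldehyde)
Product: 19 (1R,2S,3R)-2-[(1S)-1-{[tert-butyl(dimethyl)silyl]oxy}prop-2-en-1-yl]-3-methyl-3-(3-methyl-2-oxobut-3-en-1-yl)-1-(propan-2-yl)cyclopentyl 4-{[tert-butyl(dimethyl)silyl]oxy}benzoate
Conditions: (CH2O)n, iPr2NH·CF3CO2H, THF, reflux
Reagents that add atoms: none
Why: Mannich-type α-methylenation (condensation with formaldehyde, then elimination) occurs at the ethyl CH2 (C8) because the other α position (C10) is neopentyl and hindered, and no stereocentre is touched.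

**Step 7**
Reactants: 19 isopropenyl ketone
Product: 20 (3R,3aS,4S,8aR)-4-{[tert-butyl(dimethyl)silyl]oxy}-6,8a-dimethyl-7-oxo-3-(propan-2-yl)-1,2,3,3a,4,7,8,8a-octahydroazulen-3-yl 4-{[tert-butyl(dimethyl)silyl]oxy}benzoate
Conditions: Hoveyda–Grubbs second-generation catalyst (5 mol %), toluene (2 mM), 80 °C
Reagents that add atoms: none
Why: Ring-closing metathesis of the terminal allylic alkene with the 1,1-disubstituted enone alkene closes ring B as the trisubstituted endocyclic enone, driven by loss of ethene, and the trans ring fusion is already fixed by C1 and C5.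

**Step 8**
Reactants: 20 bis-silyl ether
Product: 21 (3R,3aS,4S,8aR)-4-hydroxy-6,8a-dimethyl-7-oxo-3-(propan-2-yl)-1,2,3,3a,4,7,8,8a-octahydroazulen-3-yl 4-hydroxybenzoate (target)
Conditions: HF·pyridine, pyridine, THF, 0 °C to rt
Reagents that add atoms: none
Why: Fluoride-mediated cleavage of both silyl ethers under buffered acidic conditions is chosen because basic fluoride could move the aroyl group from the tertiary O4 to the freed secondary O6, and all four stereocentres stay untouched.

**Compound list**
1 | but-1-yne | CCC#C | starting material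
2 | 3-methylcyclopent-2-en-1-one | CC1=CC(=O)CC1 | starting material
3 | acrolein | C=CC=O | starting material
4 | but-1-en-2-yl(diisobutyl)aluminium | CCC(=C)[Al](CC(C)C)CC(C)C | intermediate
5 | diisobutylaluminium (3S)-3-(but-1-en-2-yl)-3-methylcyclopent-1-en-1-olate | CCC(=C)[C@@]1(C)CCC(O[Al](CC(C)C)CC(C)C)=C1 | intermediate
6 | (2S,3S)-3-(but-1-en-2-yl)-2-[(1S)-1-hydroxyprop-2-en-1-yl]-3-methylcyclopentan-1-one | C=C[C@H](O)[C@@H]1[C@](C)(CCC1=O)C(=C)CC | intermediate
7 | TBS ether of 6 | C=C[C@H](O[Si](C)(C)C(C)(C)C)[C@@H]1[C@](C)(CCC1=O)C(=C)CC | intermediate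
8 | (4-bromophenoxy)(tert-butyl)dimethylsilane | CC(C)(C)[Si](C)(C)Oc1ccc(Br)cc1 | starting material
9 | carbon dioxide | O=C=O | starting material
10 | (4-{[tert-butyl(dimethyl)silyl]oxy}phenyl)lithium | [Li]c1ccc(O[Si](C)(C)C(C)(C)C)cc1 | intermediate
11 | 4-{[tert-butyl(dimethyl)silyl]oxy}benzoic acid | CC(C)(C)[Si](C)(C)Oc1ccc(cc1)C(=O)O | intermediate
12 | isopropylmagnesium chloride | CC(C)[Mg]Cl | starting material
13 | 4-{[tert-butyl(dimethyl)silyl]oxy}benzoyl chloride | CC(C)(C)[Si](C)(C)Oc1ccc(cc1)C(=O)Cl | intermediate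
14 | chloromagnesium (1R,2S,3S)-cyclopentan-1-olate formed from 7 and 12 | C=C[C@H](O[Si](C)(C)C(C)(C)C)[C@@H]1[C@](C)(CC[C@@]1(O[Mg]Cl)C(C)C)C(=C)CC | intermediate
15 | (1R,2S,3S)-butenyl tertiary aroyl ester | C=C[C@H](O[Si](C)(C)C(C)(C)C)[C@@H]1[C@](C)(CC[C@@]1(OC(=O)c1ccc(O[Si](C)(C)C(C)(C)C)cc1)C(C)C)C(=C)CC | intermediate
16 | 2-hydroxy-2-(cyclopentyl)butyl(phenyl)-λ3-iodanyl tosylate (carbinol centre either way) | C=C[C@H](O[Si](C)(C)C(C)(C)C)[C@@H]1[C@](C)(CC[C@@]1(OC(=O)c1ccc(O[Si](C)(C)C(C)(C)C)cc1)C(C)C)C(O)(CC)CI(c1ccccc1)OS(=O)(=O)c1ccc(C)cc1 | intermediate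
17 | (1R,2S,3R)-2-oxobutyl ester | C=C[C@H](O[Si](C)(C)C(C)(C)C)[C@@H]1[C@](C)(CC[C@@]1(OC(=O)c1ccc(O[Si](C)(C)C(C)(C)C)cc1)C(C)C)CC(=O)CC | intermediate
18 | formaldehyde | C=O | starting material
19 | (1R,2S,3R)-isopropenyl ketone ester | C=C[C@H](O[Si](C)(C)C(C)(C)C)[C@@H]1[C@](C)(CC[C@@]1(OC(=O)c1ccc(O[Si](C)(C)C(C)(C)C)cc1)C(C)C)CC(=O)C(C)=C | intermediate
20 | (3R,3aS,4S,8aR)-bis-TBS ether of the target | CC1=C[C@H](O[Si](C)(C)C(C)(C)C)[C@@H]2[C@](C)(CC[C@@]2(OC(=O)c2ccc(O[Si](C)(C)C(C)(C)C)cc2)C(C)C)CC1=O | intermediate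
21 | CNP0153637.1 | CC1=C[C@H](O)[C@@H]2[C@](C)(CC[C@@]2(OC(=O)c2ccc(O)cc2)C(C)C)CC1=O | target

**Step count**
- Total step count: 8.
- Longest linear sequence: 7 (steps 1, 2, 4, 5, 6, 7, 8).

**Steps most likely to fail**

*Step 5 (new oxidative 1,2-shift).*
- Risks: attack at the vinyl group, solvent capture without the shift, or loss of silyl groups.
- Fallback with known chemistry, setting out from 15 and coming back at 17: buffered mCPBA epoxidises the more electron-rich 1,1-disubstituted alkene to the 2-ethyl-2-cyclopentyloxirane F1. MgBr2·OEt2 opens it at the CH2 terminus to the tertiary bromohydrin F2. AgOTf with 2,6-di-tert-butylpyridine then triggers the classical halohydrin semipinacol rearrangement, in which the tertiary ring carbon again migrates, to give 17.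

*Step 4 (isopropyl addition and acylation of a very hindered alkoxide).*
- Risks: reduction or enolisation of the ketone, poor facial selectivity, or no acylation.
- Fallback setting out from 7 and coming back at 15: the addition is quenched with water and the tertiary alcohol F3 is isolated. KH and 1,1'-carbonyldiimidazole convert it into the small, reactive imidazole-1-carboxylate F4. The arylmagnesium bromide F5 (from 8 and Mg) adds once to F4. The ester is thus completed by C(aryl)–C(O) bond formation instead of attack of the hindered oxygen on a bulky aroyl chloride.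

*Step 1 (three-component conjugate addition and aldol).*
- Risks: a sluggish aluminium enolate or a poor anti/syn ratio at C6.
- Fallback setting out from 5 and coming back at 6: the enolate is trapped with Et3SiOTf as the triethylsilyl enol ether F6, which is isolated. MeLi regenerates the regiodefined lithium enolate F7. (c-C6H11)2BCl gives the dicyclohexylboron enolate F8. Its boron aldol with 3, followed by H2O2 work-up, delivers the anti aldol 6.

**Further compounds**
F1 | step 5 | 2-ethyl-2-cyclopentyloxirane derived from 15 (oxirane centre either way) | C=C[C@H](O[Si](C)(C)C(C)(C)C)[C@@H]1[C@](C)(CC[C@@]1(OC(=O)c1ccc(O[Si](C)(C)C(C)(C)C)cc1)C(C)C)C1(CC)CO1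
F2 | step 5 | tertiary bromohydrin (1-bromo-2-hydroxybutan-2-yl group on C1) | C=C[C@H](O[Si](C)(C)C(C)(C)C)[C@@H]1[C@](C)(CC[C@@]1(OC(=O)c1ccc(O[Si](C)(C)C(C)(C)C)cc1)C(C)C)C(O)(CC)CBr
F3 | step 4 | (1R,2S,3S)-tertiary alcohol | C=C[C@H](O[Si](C)(C)C(C)(C)C)[C@@H]1[C@](C)(CC[C@@]1(O)C(C)C)C(=C)CC
F4 | step 4 | (1R,2S,3S)-cyclopentyl imidazole-1-carboxylate | C=C[C@H](O[Si](C)(C)C(C)(C)C)[C@@H]1[C@](C)(CC[C@@]1(OC(=O)n1ccnc1)C(C)C)C(=C)CC
F5 | step 4 | (4-{[tert-butyl(dimethyl)silyl]oxy}phenyl)magnesium bromide | Br[Mg]c1ccc(O[Si](C)(C)C(C)(C)C)cc1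
F6 | step 1 | (3S)-triethylsilyl enol ether | CCC(=C)[C@@]1(C)CCC(O[Si](CC)(CC)CC)=C1
F7 | step 1 | (3S)-lithium enolate | CCC(=C)[C@@]1(C)CCC(O[Li])=C1
F8 | step 1 | (3S)-dicyclohexylboron enolate | CCC(=C)[C@@]1(C)CCC(OB(C2CCCCC2)C2CCCCC2)=C1
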